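## Structural features

The target 14 is a flavanonol. Aromatic ring A and the dihydropyranone ring C are fused along C4a–C8a to a chroman-4-one, and ring B is attached to C2 through the C2–C1' bond. C2 (R; benzylic and bound to O1) and C3 (R; the carbinol next to the C4 ketone) are adjacent stereocentres whose aryl and hydroxyl groups are trans and both equatorial, the more stable arrangement. Ring A carries O1, a 5-OH hydrogen-bonded to the C4 carbonyl, a 7-OH and a prenyl (3-methylbut-2-enyl) group at C8; ring B carries 4'-OH and a second prenyl group at C3'. The core is fragile in four ways: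
- base enolises C3 and expels the O1 phenoxide, which opens ring C and endangers C2;
- the α-ketol is easily dehydrogenated to the flavonol;
- each prenyl group lies ortho to a phenolic oxygen (C3' to O4', C8 to O7), so acid closes 2,2-dimethylchroman rings;
- the trisubstituted alkenes rule out hydrogenolysis.

The skeleton and both stereocentres already exist in the natural flavanonol 3. The real difficulty is therefore the regioselective attachment of two C5 units (at C8 rather than the equally nucleophilic C6, and only once on ring B) and the differentiation of four hydroxyl groups. The key step exploits the fact that C3' is ortho to O4' and C8 is para to O5: an allyl ether on O4' reaches C3' by one [3,3] shift, and an allyl ether on O5 reaches C8 by two successive [3,3] shifts through C6.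

## Logic of the disconnections

**14 ⇒ 13.** The O7–Si and O3–Si bonds are cut. The last operation may be neither acidic (chroman closure at O4'/C3' and O7/C8), nor strongly basic (ring C opening), nor reductive (alkenes). Silicon on oxygen is the one mask that leaves under buffered fluoride. The demand is that both silyl groups fall in a single near-neutral treatment.

**13 ⇒ 8.** The two aryl–CH2 bonds, C8–CH2 and C3'–CH2, are cut and each C5 unit is moved back onto the neighbouring phenol oxygen. This removes both C–C bonds in one operation and reduces the problem to O-alkylation of an intact flavanonol. The forward step must satisfy four demands: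
- the O4' ether must be the tertiary 1,1-dimethylallyl isomer, because one allyl inversion then delivers a normal prenyl group;
- the O5 ether must be the primary prenyl isomer, because two inversions restore it;
- O7 must be blocked so that the second shift passes through an enol ether and not a free phenol;
- O3 must not offer a competing α-ketol chelate to the trivalent europium Lewis acid that has to sit between O4 and O5.

**8 ⇒ 6 + 7.** The O5–CH2 bond is cut. In 6 the 5-OH is the only remaining free hydroxyl, so no selectivity question arises. The forward step must alkylate a hydrogen-bonded, peri-hindered phenol without base and at the primary allyl carbon only; a neutral redox condensation meets this.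

**6 ⇒ 5.** The O3–Si bond is cut. The 3-OH of 5 is its only alcohol; left free it would compete as the alcohol partner in the next step and later bind the europium. The demand is silylation of a hindered secondary alcohol without touching the chelated 5-OH.

**5 ⇒ 4 + 2.** The O4'–C(CH3)2 bond is cut. A tertiary allyl aryl ether cannot be made by direct substitution, but a π-allyl complex of zerovalent palladium generated from the tertiary carbonate forms it under almost neutral conditions. The demand is attack at the substituted allyl terminus under kinetic control, by the only unhindered phenol of 4.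

**4 ⇒ 3.** The O7–Si bond is cut. The 7-OH, para to the carbonyl, is the most acidic hydroxyl of 3 and reacts first; masking it makes 4'-OH the next most reactive site. The demand is mono-silylation.

**2 ⇒ 1.** The carbonate C–O bond is cut, leading back to the commercial tertiary allylic alcohol. The forward step is a routine O-acylation of its alkoxide.

## Other disconnections considered

**Alternative 1:** The O1–C8a bond of the tetrakis-O-MOM-protected target A1 is cut, leading back to the open-chain β-hydroxy ketone A2. In A2 an ortho-fluoroaryl ketone already carries the ring A prenyl group and both stereocentres. The forward key step would be base-induced intramolecular SNAr: the C2 alkoxide adds to C8a, the ortho acyl group stabilises the Meisenheimer intermediate, fluoride leaves and ring C closes in the 6-exo mode.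
- In its favour: the C8 position of the prenyl group is fixed by the building block and never depends on a migration. On this point it is better than the chosen plan. It is convergent and independent of the supply of 3, so either enantiomer and analogues would be accessible, which is also better.
- Against it: A2 is an aldol, so the base needed for the closure can also cause retro-aldol cleavage of C2–C3, dehydration, or epimerisation at C3. The fluorine is flanked by a prenyl group and the acyl group. A2 requires de novo stereocontrol and two separately prenylated aromatic fragments. Going from A1 to 14 means removing four acetals with acid in the presence of two o-prenylphenols.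
- Comparison: both plans end with the same skeleton. Mechanistically a single polar bond formation is simpler to analyse than three pericyclic events, which counts as equal or slightly better. In step economy and in safety of the final deprotection the chosen plan is clearly ahead.

**Alternative 2:** The C8–C8a and C4a–C5 bonds of A3 are cut, leading back to the chiral bromo-dihydropyranone A4 and the prenyl-substituted 1-methoxy-1,3-bis(trimethylsilyloxy)diene A5. The forward key step would be a formal [4+2] annulation: the nucleophilic diene terminus attacks C8a and the ketene acetal carbon attacks C4a. Eliminations then remove the bromine, the methoxy group and the silyl groups and aromatise ring A.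
- In its favour: ring A would arrive with both phenols free and the prenyl group unambiguously at C8. That is better than the chosen plan on regiochemistry and on ring A protection.
- Against it: the enone of A4 is a β-oxygenated, electron-rich acceptor and A5 is substituted at its reacting terminus, so the cycloaddition is expected to be sluggish. C3, α to the ketone, would be exposed to the acid released on aromatisation. A4 needs a multi-step enantioselective synthesis. The remaining aryl acetal of A3 must still be removed with acid next to an o-prenylphenol.
- Comparison: the idea is the most elegant structurally. Its mechanism is less well precedented for this substrate class than sigmatropic transfer on flavonoid ethers, and it is much longer than a route from 3.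

**Alternative 3:** The C4–C4a bond of A6 is cut, leading back to the aryl bromide A7, in which ring A is tethered through O1 to an N-methoxy-N-methylamide. The forward key step would be a Parham cyclisation: bromine–lithium exchange with an alkyllithium at low temperature, then 6-exo attack of the aryllithium on the amide carbonyl. The chelated tetrahedral intermediate releases the ketone only on work-up.
- In its favour: the C–C bond forms at low temperature, over-addition is excluded, and the ring A substitution pattern is fixed beforehand. On regiochemistry and thermal mildness it equals or betters the chosen plan.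
- Against it: A7 needs an intermolecular, stereodefined benzylic C2–O1 ether to a hindered phenol, at a p-alkoxybenzylic carbon that ionises easily. Deprotonation at C3 would expel the β-aryloxide. The end game again requires acid to remove three acetals in the presence of o-prenylphenols.
- Comparison: it is structurally equivalent and mechanistically well understood, but it rebuilds stereocentres and rings that the chosen plan takes intact from 3 and is far longer.

Key step: step 6

Remarks on the chemistry:
- Assumption: commercial (+)-aromadendrin 3 is the enantiopure (2R,3R)-trans isomer, so both stereocentres of 14 are carried through unchanged.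
- Structure check: in 14, 13 and 8 the ring A side chain sits on the carbon between C8a and C7 (C8), and C2 and C3 are R,R as in 3. No correction of these structures is needed.
- Precursor design: a leaner precursor with a TBS ether at O7 and a free 3-OH was weighed and set aside. An aryl TBS ether para to the ketone is a vinylogous silyl ester and is at risk from the alkoxide, phenoxide and hydrazide nucleophiles of steps 3 and 5; TIPS is used instead. The free α-ketol would compete as alcohol in step 5 and as a chelating ligand for europium in step 6; it is masked as a TES ether at the cost of one step. Both silyl groups leave together in step 7.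

## Route

Step 1
Reactants: 1 2-methylbut-3-en-2-ol
Product: 2 tert-butyl 2-methylbut-3-en-2-yl carbonate
Conditions: n-BuLi, THF, −78 °C; then Boc2O, −78 °C to rt
Reagents that add atoms: di-tert-butyl dicarbonate, CC(C)(C)OC(=O)OC(=O)OC(C)(C)C
Why: O-alkoxycarbonylation of a lithium tertiary alkoxide by the dicarbonate; the alkoxide is formed first because the hindered tertiary alcohol is not acylated under neutral conditions, and the product is the usual π-allyl precursor for the next branch point.

Step 2
Reactants: 3 (+)-aromadendrin
Product: 4 7-O-TIPS-aromadendrin
Conditions: TIPSCl (1.05 equiv), imidazole, DMF, −10 to 0 °C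
Reagents that add atoms: triisopropylsilyl chloride, CC(C)[Si](Cl)(C(C)C)C(C)C
Why: Regioselective phenol silylation: the 7-OH, para to the C4 carbonyl, is the most acidic and should react first with one equivalent at low temperature, the chelated 5-OH and the hindered secondary 3-OH are too slow for the bulky chloride, and 4'-OH is held back by stoichiometry; any bis-silyl ether can be returned to 3 with fluoride.

Step 3
Reactants: 4 7-O-TIPS-aromadendrin; 2 tert-butyl 2-methylbut-3-en-2-yl carbonate
Product: 5 4'-O-(1,1-dimethylallyl)-7-O-TIPS-aromadendrin
Conditions: Pd(PPh3)4 (3 mol %), THF, 0 °C, quench at full conversion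
Reagents that add atoms: none
Why: Decarboxylative Tsuji–Trost O-allylation: zerovalent palladium ionises 2 to a 1,1-dimethyl-π-allyl cation and tert-butoxide, which deprotonates the only unchelated phenol (4'-OH), and the phenoxide attacks the substituted terminus under kinetic control to give the tertiary ether; low temperature and an early quench should prevent re-ionisation to the linear prenyl ether, and the base-sensitive ring C sees only a phenol-buffered medium.

Step 4
Reactants: 5 4'-O-(1,1-dimethylallyl)-7-O-TIPS-aromadendrin
Product: 6 3-O-TES-4'-O-(1,1-dimethylallyl)-7-O-TIPS-aromadendrin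
Conditions: TESCl, imidazole, DMF, 0 °C to rt
Reagents that add atoms: triethylsilyl chloride, CC[Si](Cl)(CC)CC
Why: Alcohol silylation: the 3-OH is the only alcohol, the hydrogen-bonded 5-OH is expected to stay free (a trace of 5-O-silyl ether would hydrolyse on work-up), and the weakly acidic imidazolium salt does not ionise the tertiary allyl ether.

Step 5
Reactants: 6 3-O-TES-4'-O-(1,1-dimethylallyl)-7-O-TIPS-aromadendrin; 7 3-methylbut-2-en-1-ol
Product: 8 3-O-TES-5-O-prenyl-4'-O-(1,1-dimethylallyl)-7-O-TIPS-aromadendrin
Conditions: PPh3, DIAD, THF, 0 °C to rt
Reagents that add atoms: none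
Why: Mitsunobu etherification: the betaine deprotonates the only acidic hydroxyl (5-OH), the primary allylic alcohol is activated as its oxyphosphonium salt and is displaced at CH2 in SN2 fashion to give the unrearranged prenyl ether; the medium is neutral, so ring C, the silyl ethers and the tertiary allyl ether should survive, and with O3 silylated no second alcohol competes.

Step 6
Reactants: 8 3-O-TES-5-O-prenyl-4'-O-(1,1-dimethylallyl)-7-O-TIPS-aromadendrin
Product: 13 3-O-TES-7-O-TIPS-lespedezaflavanone C, via ring A ortho-dienone 9 (not isolated), via ring A para-dienone 10 (not isolated), via 8-prenyl 5-phenol 11 (not isolated), via ring B ortho-dienone 12 (not isolated)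
Conditions: Eu(fod)3 (10 mol %), NaHCO3, PhCl, 85 °C, then 120 °C
Reagents that add atoms: none
Why: Trivalent europium chelates O4 and O5 and so accelerates an aromatic Claisen [3,3] shift of the O5 prenyl group to C6, the only open ortho position, giving dienone 9 with a 1,1-dimethylallyl group on an sp3 carbon. A Cope [3,3] shift across C6–C7–C8 should then outrun enolisation, because it relieves the crowding between the quaternary carbon and the 7-silyloxy group and the aprotic medium offers no proton shuttle; it gives para-dienone 10, which tautomerises to the chelated 5-phenol 11 with a normal prenyl group at C8. At the higher temperature the ring B tertiary ether undergoes a thermal ortho-Claisen shift through a chair transition state to dienone 12, which enolises to 13; the single allyl inversion turns the 1,1-dimethylallyl ether into a normal prenyl group, and C3' and C5' are equivalent, so only one regioisomer can form. The closest known reaction types are the Eu(fod)3-promoted para-Claisen–Cope rearrangement of 5-O-prenylflavonoids and the ortho-Claisen rearrangement of aryl 1,1-dimethylallyl ethers. No ring is closed and no lasting stereocentre is created; the sp3 centres of 9, 10 and 12 disappear on rearomatisation. The selectivity needed is C8 over C6, and it is secured by placing the migrating group on O5 (C4a is blocked, so the first shift can only reach C6 and the second can only continue to C8) with O7 capped as a silyl enol ether partner. The 3-O-TES group keeps the europium away from an α-ketol chelate, NaHCO3 scavenges acid that could close a chroman from 4'-OH and the C3' prenyl group, and the neutral aprotic medium leaves C2 and C3 untouched.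

Step 7
Reactants: 13 3-O-TES-7-O-TIPS-lespedezaflavanone C
Product: 14 lespedezaflavanone C
Conditions: TBAF/AcOH (1:1, 3 equiv), THF, 0 °C to rt
Reagents that add atoms: none
Why: Fluoride-induced desilylation of the aryl TIPS ether and the alkyl TES ether in one operation; acetic acid protonates each phenoxide or alkoxide as it forms, so ring C should not open and C2 should not epimerise, and no acid strong enough to cyclise the o-prenylphenols is present.

## Compound list

1 | 2-methylbut-3-en-2-ol | C=CC(C)(C)O | starting material
2 | tert-butyl 2-methylbut-3-en-2-yl carbonate | C=CC(C)(C)OC(=O)OC(C)(C)C | intermediate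
3 | (+)-aromadendrin, (2R,3R)-3,5,7-trihydroxy-2-(4-hydroxyphenyl)chroman-4-one | Oc1ccc(cc1)[C@H]1Oc2cc(O)cc(O)c2C(=O)[C@@H]1O | starting material
4 | (2R,3R)-3,5-dihydroxy-2-(4-hydroxyphenyl)-7-(triisopropylsilyloxy)chroman-4-one | Oc1ccc(cc1)[C@H]1Oc2cc(O[Si](C(C)C)(C(C)C)C(C)C)cc(O)c2C(=O)[C@@H]1O | intermediate
5 | (2R,3R)-3,5-dihydroxy-2-[4-(2-methylbut-3-en-2-yloxy)phenyl]-7-(triisopropylsilyloxy)chroman-4-one | C=CC(C)(C)Oc1ccc(cc1)[C@H]1Oc2cc(O[Si](C(C)C)(C(C)C)C(C)C)cc(O)c2C(=O)[C@@H]1O | intermediate
6 | (2R,3R)-5-hydroxy-2-[4-(2-methylbut-3-en-2-yloxy)phenyl]-3-(triethylsilyloxy)-7-(triisopropylsilyloxy)chroman-4-one | C=CC(C)(C)Oc1ccc(cc1)[C@H]1Oc2cc(O[Si](C(C)C)(C(C)C)C(C)C)cc(O)c2C(=O)[C@@H]1O[Si](CC)(CC)CC | intermediate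
7 | 3-methylbut-2-en-1-ol | CC(C)=CCO | starting material
8 | (2R,3R)-5-(3-methylbut-2-enyloxy)-2-[4-(2-methylbut-3-en-2-yloxy)phenyl]-3-(triethylsilyloxy)-7-(triisopropylsilyloxy)chroman-4-one (precursor of the key step) | C=CC(C)(C)Oc1ccc(cc1)[C@H]1Oc2cc(O[Si](C(C)C)(C(C)C)C(C)C)cc(OCC=C(C)C)c2C(=O)[C@@H]1O[Si](CC)(CC)CC | intermediate
9 | (2R,3R)-6-(2-methylbut-3-en-2-yl)-2-[4-(2-methylbut-3-en-2-yloxy)phenyl]-3-(triethylsilyloxy)-7-(triisopropylsilyloxy)-2,3-dihydro-4H-chromene-4,5(6H)-dione, C6 undefined (transient) | C=CC(C)(C)Oc1ccc(cc1)[C@H]1OC2=C(C(=O)[C@@H]1O[Si](CC)(CC)CC)C(=O)C(C(C)(C)C=C)C(O[Si](C(C)C)(C(C)C)C(C)C)=C2 | intermediate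
10 | (2R,3R)-8-(3-methylbut-2-enyl)-2-[4-(2-methylbut-3-en-2-yloxy)phenyl]-3-(triethylsilyloxy)-7-(triisopropylsilyloxy)-2,3-dihydro-4H-chromene-4,5(8H)-dione, C8 undefined (transient) | C=CC(C)(C)Oc1ccc(cc1)[C@H]1OC2=C(C(=O)[C@@H]1O[Si](CC)(CC)CC)C(=O)C=C(O[Si](C(C)C)(C(C)C)C(C)C)C2CC=C(C)C | intermediate
11 | (2R,3R)-5-hydroxy-8-(3-methylbut-2-enyl)-2-[4-(2-methylbut-3-en-2-yloxy)phenyl]-3-(triethylsilyloxy)-7-(triisopropylsilyloxy)chroman-4-one | C=CC(C)(C)Oc1ccc(cc1)[C@H]1Oc2c(CC=C(C)C)c(O[Si](C(C)C)(C(C)C)C(C)C)cc(O)c2C(=O)[C@@H]1O[Si](CC)(CC)CC | intermediate
12 | (2R,3R)-5-hydroxy-8-(3-methylbut-2-enyl)-2-[3-(3-methylbut-2-enyl)-4-oxocyclohexa-1,5-dien-1-yl]-3-(triethylsilyloxy)-7-(triisopropylsilyloxy)chroman-4-one, ring B sp3 carbon undefined (transient) | O=C1C=CC(=CC1CC=C(C)C)[C@H]1Oc2c(CC=C(C)C)c(O[Si](C(C)C)(C(C)C)C(C)C)cc(O)c2C(=O)[C@@H]1O[Si](CC)(CC)CC | intermediate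
13 | (2R,3R)-5-hydroxy-2-[4-hydroxy-3-(3-methylbut-2-enyl)phenyl]-8-(3-methylbut-2-enyl)-3-(triethylsilyloxy)-7-(triisopropylsilyloxy)chroman-4-one (product of the key step) | CC(C)=CCc1cc(ccc1O)[C@H]1Oc2c(CC=C(C)C)c(O[Si](C(C)C)(C(C)C)C(C)C)cc(O)c2C(=O)[C@@H]1O[Si](CC)(CC)CC | intermediate
14 | lespedezaflavanone C, (2R,3R)-3,5,7-trihydroxy-2-[4-hydroxy-3-(3-methylbut-2-enyl)phenyl]-8-(3-methylbut-2-enyl)chroman-4-one | CC(C)=CCc1cc([C@H]2Oc3c(CC=C(C)C)c(O)cc(O)c3C(=O)[C@@H]2O)ccc1O | target

## Step count and least certain steps

Total step count: 7. Longest linear sequence: 6 (steps 2 to 7, from 3); step 1 is a one-step branch that joins at step 3.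

**Step 6 (key step).** The most likely failure is europium-assisted ionisation of the tertiary allyl aryl ether, which would lose the C5 unit before the thermal [3,3] shift can occur. Lewis-acid cyclisation of the newly formed o-prenylphenol during the hotter stage is the second risk; premature enolisation of the C6 dienone is the third. The fallback separates the two rearrangements and inserts a protection between them, so that ring B never meets the Lewis acid as an ether or as a free o-prenylphenol. It sets out from 8. Heating 8 without europium (toluene, NaHCO3, 110 °C) should rearrange ring B only, since the 5-O-prenyl ether needs far higher temperatures without a Lewis acid, and give the 3'-prenyl-4'-phenol F1. TESCl and imidazole would cap the new phenol as the 4'-O-TES ether F2. Eu(fod)3 with NaHCO3 in PhCl at 85 °C would then carry out the para-Claisen–Cope sequence on ring A alone and give the tris-silyl ether F3. The same buffered fluoride treatment as in step 7 removes all three silyl groups, so the fallback comes back to the route at 14.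

**Step 3.** The likely failure is loss of branched selectivity, either by attack at the unsubstituted allyl terminus or by palladium-mediated re-ionisation of the tertiary ether and drift to the linear prenyl ether. Silyl transfer from O7 under the transient alkoxide is a lesser risk. The fallback builds the tertiary C–O bond by a copper-catalysed propargylic substitution, where no regiochemical choice exists, and sets out from 4. 3-Chloro-3-methylbut-1-yne with catalytic CuCl2·2H2O and DBU in MeCN at 0 °C would give the 1,1-dimethylpropargyl ether F4. Semi-hydrogenation (H2, Pd/CaCO3 poisoned with Pb(OAc)2, quinoline, EtOAc) would reduce the alkyne to the vinyl group; F4 contains no other alkene at this stage. The fallback comes back to the route at 5.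

**Step 5.** The likely failure is sluggish reaction of the hydrogen-bonded, peri-hindered 5-OH, with the betaine consumed unproductively, or attack of the hydrazide by-product on the aryl silyl ether. The fallback replaces the redox condensation by a silver-assisted etherification without soluble base: from 6, prenyl bromide and Ag2O in toluene at rt in the dark, where halide abstraction by silver drives O-alkylation of the chelated phenol. It gives 8 directly, so it sets out from 6, comes back at 8 and makes no new compound.

## Further compounds

F1 | step 6 | (2R,3R)-2-[4-hydroxy-3-(3-methylbut-2-enyl)phenyl]-5-(3-methylbut-2-enyloxy)-3-(triethylsilyloxy)-7-(triisopropylsilyloxy)chroman-4-one | CC(C)=CCc1cc(ccc1O)[C@H]1Oc2cc(O[Si](C(C)C)(C(C)C)C(C)C)cc(OCC=C(C)C)c2C(=O)[C@@H]1O[Si](CC)(CC)CC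
F2 | step 6 | (2R,3R)-2-[3-(3-methylbut-2-enyl)-4-(triethylsilyloxy)phenyl]-5-(3-methylbut-2-enyloxy)-3-(triethylsilyloxy)-7-(triisopropylsilyloxy)chroman-4-one | CC(C)=CCc1cc(ccc1O[Si](CC)(CC)CC)[C@H]1Oc2cc(O[Si](C(C)C)(C(C)C)C(C)C)cc(OCC=C(C)C)c2C(=O)[C@@H]1O[Si](CC)(CC)CC
F3 | step 6 | (2R,3R)-5-hydroxy-8-(3-methylbut-2-enyl)-2-[3-(3-methylbut-2-enyl)-4-(triethylsilyloxy)phenyl]-3-(triethylsilyloxy)-7-(triisopropylsilyloxy)chroman-4-one | CC(C)=CCc1cc(ccc1O[Si](CC)(CC)CC)[C@H]1Oc2c(CC=C(C)C)c(O[Si](C(C)C)(C(C)C)C(C)C)cc(O)c2C(=O)[C@@H]1O[Si](CC)(CC)CC
F4 | step 3 | (2R,3R)-3,5-dihydroxy-2-[4-(2-methylbut-3-yn-2-yloxy)phenyl]-7-(triisopropylsilyloxy)chroman-4-one | C#CC(C)(C)Oc1ccc(cc1)[C@H]1Oc2cc(O[Si](C(C)C)(C(C)C)C(C)C)cc(O)c2C(=O)[C@@H]1O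
F0 | step 5 | none | none
A1 | alternative 1 | tetrakis-O-MOM-lespedezaflavanone C | COCOc1ccc(cc1CC=C(C)C)[C@H]1Oc2c(CC=C(C)C)c(OCOC)cc(OCOC)c2C(=O)[C@@H]1OCOC
A2 | alternative 1 | (2R,3R)-1-[2-fluoro-4,6-bis(methoxymethoxy)-3-(3-methylbut-2-enyl)phenyl]-3-hydroxy-2-(methoxymethoxy)-3-[4-(methoxymethoxy)-3-(3-methylbut-2-enyl)phenyl]propan-1-one | COCOc1ccc(cc1CC=C(C)C)[C@@H](O)[C@@H](OCOC)C(=O)c1c(F)c(CC=C(C)C)c(OCOC)cc1OCOC
A3 | alternative 2 | 3-O-TBS-4'-O-MOM-lespedezaflavanone C | COCOc1ccc(cc1CC=C(C)C)[C@H]1Oc2c(CC=C(C)C)c(O)cc(O)c2C(=O)[C@@H]1O[Si](C)(C)C(C)(C)C
A4 | alternative 2 | (2R,3R)-5-bromo-3-(tert-butyldimethylsilyloxy)-2-[4-(methoxymethoxy)-3-(3-methylbut-2-enyl)phenyl]-2,3-dihydro-4H-pyran-4-one | COCOc1ccc(cc1CC=C(C)C)[C@H]1OC=C(Br)C(=O)[C@@H]1O[Si](C)(C)C(C)(C)C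
A5 | alternative 2 | 1-methoxy-7-methyl-1,3-bis(trimethylsilyloxy)octa-1,3,6-triene | COC(O[Si](C)(C)C)=CC(O[Si](C)(C)C)=CCC=C(C)C
A6 | alternative 3 | 3-O-TBS-tris-O-MOM-lespedezaflavanone C | COCOc1ccc(cc1CC=C(C)C)[C@H]1Oc2c(CC=C(C)C)c(OCOC)cc(OCOC)c2C(=O)[C@@H]1O[Si](C)(C)C(C)(C)C
A7 | alternative 3 | (2R,3R)-3-[2-bromo-3,5-bis(methoxymethoxy)-6-(3-methylbut-2-enyl)phenoxy]-2-(tert-butyldimethylsilyloxy)-N-methoxy-N-methyl-3-[4-(methoxymethoxy)-3-(3-methylbut-2-enyl)phenyl]propanamide | COCOc1ccc(cc1CC=C(C)C)[C@@H](Oc1c(CC=C(C)C)c(OCOC)cc(OCOC)c1Br)[C@@H](O[Si](C)(C)C(C)(C)C)C(=O)N(C)OC
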